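## Retrosynthetic overview

- **Feature the plan rests on:** ring A has oxygen on C5, C7 and C8a, and C4a carries the carbinol carbon C4. This is the alternating pattern of a tetraketide folded by a Claisen condensation, so ring A is made by forming C4a–C8a.
- **C3 and C4:** both stereocentres come last from the flat isoflavone, by asymmetric transfer hydrogenation with dynamic kinetic resolution. The 4'-O-allyl group is then removed.
- **Ring C (O1–C2, C2–C3):** from the 2,4,6-trihydroxydeoxybenzoin and one carbon supplied by DMF dimethyl acetal, followed by selective methylation of O7.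
- **Ring A (C4a–C8a):** Claisen cyclisation of a methyl 8-aryl-3,5,7-trioxooctanoate. Its chain is joined from the ring B arylacetic acid (C3, C4) and a keto-dioxinone (C4a to C8a).
- **Ring B:** bought as 4-hydroxy-2-methoxybenzaldehyde, then brominated and prenylated at C5' and homologated by one carbon. Ring order: B (bought), A (step 10), C (step 11).

Key step: step 10

Remark: all β-polycarbonyl compounds are written as keto tautomers although they will be keto–enol mixtures; this does not affect the chemistry.

## Route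

Step 1
Reactants: 1 4-hydroxy-2-methoxybenzaldehyde
Product: 2 5-bromo-4-hydroxy-2-methoxybenzaldehyde
Conditions: NBS (1.0 equiv), MeCN, 0 °C → rt
Reagents that add atoms: N-bromosuccinimide, O=C1CCC(=O)N1Br
Why: Electrophilic aromatic bromination; C5 is ortho to the phenol and para to the methoxy group and is unhindered, whereas the equally activated C3 is wedged between two oxygens, so one equivalent should brominate C5 only.

Step 2
Reactants: 2 5-bromo-4-hydroxy-2-methoxybenzaldehyde; 3 allyl bromide
Product: 4 4-(allyloxy)-5-bromo-2-methoxybenzaldehyde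
Conditions: allyl bromide, K2CO3, DMF, rt
Reagents that add atoms: allyl bromide 3, C=CCBr
Why: Williamson ether synthesis on the acidic para-formyl phenol; the allyl ether tolerates the bases, organometals and hydride sources used later and can be removed at the end without acid.

Step 3
Reactants: 4 4-(allyloxy)-5-bromo-2-methoxybenzaldehyde
Product: 5 2-[4-(allyloxy)-5-bromo-2-methoxyphenyl]-1,3-dioxolane
Conditions: HOCH2CH2OH, p-TsOH (cat.), toluene, reflux (Dean–Stark); Et3N quench
Reagents that add atoms: ethylene glycol, OCCO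
Why: Acid-catalysed acetalisation with azeotropic removal of water masks the aldehyde against the organolithium of step 4.

Step 4
Reactants: 5 2-[4-(allyloxy)-5-bromo-2-methoxyphenyl]-1,3-dioxolane; 6 prenyl bromide (1-bromo-3-methylbut-2-ene)
Product: 9 4-(allyloxy)-2-methoxy-5-(3-methylbut-2-enyl)benzaldehyde, via aryllithium 7 (not isolated), via prenylated dioxolane 8 (not isolated)
Conditions: n-BuLi, THF, −78 °C; CuBr·SMe2 (1.0 equiv), −78 → −40 °C; prenyl bromide, −78 → 0 °C; then 1 M HCl, THF, rt
Reagents that add atoms: prenyl bromide 6, CC(C)=CCBr; water, O; n-butyllithium, [Li]CCCC (lithium of 7 only)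
Why: Bromine–lithium exchange at −78 °C outruns any attack on the allyl ether, transmetalation to the arylcopper prevents carbolithiation of the neighbouring O-allyl group and gives allylic substitution at the primary carbon of prenyl bromide (the other terminus is fully substituted), and the electron-rich acetal is cleaved in the dilute acid work-up, which leaves the trisubstituted alkene alone.

Step 5
Reactants: 9 4-(allyloxy)-2-methoxy-5-(3-methylbut-2-enyl)benzaldehyde
Product: 11 2-[4-(allyloxy)-2-methoxy-5-(3-methylbut-2-enyl)phenyl]acetonitrile, via N-formyl tosyl enamine 10 (not isolated)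
Conditions: TosMIC, t-BuOK, DME, −35 °C; then MeOH, reflux
Reagents that add atoms: tosylmethyl isocyanide, [C-]#[N+]CS(=O)(=O)c1ccc(C)cc1
Why: Van Leusen reductive cyanation; the TosMIC anion adds to the aldehyde, the oxazoline opens to 10, and methanolysis of the formyl group followed by loss of sulfinate gives the one-carbon homologue under purely basic conditions that suit the prenyl group.

Step 6
Reactants: 11 2-[4-(allyloxy)-2-methoxy-5-(3-methylbut-2-enyl)phenyl]acetonitrile
Product: 13 2-[4-(allyloxy)-2-methoxy-5-(3-methylbut-2-enyl)phenyl]acetic acid, via primary amide 12 (not isolated)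
Conditions: KOH, EtOH/H2O, reflux; then cold 1 M HCl to pH 3
Reagents that add atoms: potassium hydroxide, [K+].[OH-]; water, O
Why: Alkaline nitrile hydrolysis through the amide; aryl allyl ether, aryl methyl ether and prenyl group are inert to aqueous hydroxide, and the short cold acidification only protonates the carboxylate.

Step 7
Reactants: 14 2,2,6-trimethyl-4H-1,3-dioxin-4-one
Product: 16 2,2-dimethyl-6-(2-oxopropyl)-4H-1,3-dioxin-4-one, via lithium dienolate 15 (not isolated)
Conditions: LiN(SiMe3)2, THF, −78 °C; AcCl (0.5 equiv), −78 → −20 °C; 1 M HCl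
Reagents that add atoms: acetyl chloride, CC(=O)Cl; LiN(SiMe3)2, [Li]N([Si](C)(C)C)[Si](C)(C)C (lithium of 15 only)
Why: Vinylogous deprotonation of the dioxinone and Claisen-type C-acylation of the dienolate at its exocyclic carbon; the enolate is taken in twofold excess because the more acidic product consumes one equivalent.

Step 8
Reactants: 13 2-[4-(allyloxy)-2-methoxy-5-(3-methylbut-2-enyl)phenyl]acetic acid; 16 2,2-dimethyl-6-(2-oxopropyl)-4H-1,3-dioxin-4-one
Product: 19 6-{5-[4-(allyloxy)-2-methoxy-5-(3-methylbut-2-enyl)phenyl]-2,4-dioxopentyl}-2,2-dimethyl-4H-1,3-dioxin-4-one, via acyl imidazolide 17 (not isolated), via dilithio dianion 18 (not isolated)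
Conditions: 13, CDI, THF, rt; separately 16 (3 equiv), LiN(i-Pr)2 (6 equiv), THF, −78 °C, then Et2Zn, → −20 °C; combine, −20 → 0 °C; 1 M HCl, 0 °C
Reagents that add atoms: 1,1'-carbonyldiimidazole, O=C(n1ccnc1)n1ccnc1 (imidazolyl group of 17 only); LiN(i-Pr)2, [Li]N(C(C)C)C(C)C (lithium of 18 only)
Why: CDI activation and Claisen-type C-acylation of a 1,3-dicarbonyl dianion at its more basic terminal carbon; diethylzinc lowers the basicity of the dienolate so that acyl transfer should outrun deprotonation of the benzylic CH2 of 17, and the excess of cheap dianion absorbs the imidazole N–H and the acidic product.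

Step 9
Reactants: 19 6-{5-[4-(allyloxy)-2-methoxy-5-(3-methylbut-2-enyl)phenyl]-2,4-dioxopentyl}-2,2-dimethyl-4H-1,3-dioxin-4-one
Product: 21 methyl 8-[4-(allyloxy)-2-methoxy-5-(3-methylbut-2-enyl)phenyl]-3,5,7-trioxooctanoate, via acylketene 20 (not isolated)
Conditions: MeOH (20 equiv), toluene, 110 °C, sealed tube; concentrate, use crude at once
Reagents that add atoms: methanol, CO
Why: Retro-hetero-Diels–Alder fragmentation of a dioxinone needs about 100 °C or more, hence toluene in a sealed tube instead of boiling methanol; acetone is lost, the excess methanol captures acylketene 20 before its own enol oxygen can, and the aryl allyl ether is still far below the temperature of an aromatic Claisen rearrangement.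

Step 10
Reactants: 21 methyl 8-[4-(allyloxy)-2-methoxy-5-(3-methylbut-2-enyl)phenyl]-3,5,7-trioxooctanoate
Product: 23 2-[4-(allyloxy)-2-methoxy-5-(3-methylbut-2-enyl)phenyl]-1-(2,4,6-trihydroxyphenyl)ethanone, via 2-acylcyclohexane-1,3,5-trione 22 (not isolated)
Conditions: Mg(OMe)2 (5 equiv), MeOH, 65 °C; then cold 1 M HCl to pH 4
Reagents that add atoms: none
Why: Mg(OMe)2 turns 21 into a chelated magnesium polyenolate; its C4a carbon, flanked by the C4 and C5 carbonyls, adds to the ester carbon C8a, methoxide leaves, and trione 22 tautomerises to the phloroglucinol, which is held as its magnesium phenolate so that the sequence does not run back. The reaction type is the intramolecular Claisen (Dieckmann-type) condensation of 3,5,7-triketo esters to acylphloroglucinols, known with magnesium methoxide for such esters and for the related 6-(acylmethyl)-4-hydroxy-2-pyrones. Ring A (C4a–C5–C6–C7–C8–C8a) closes 6-exo-trig, the ester C=O lying outside the ring being formed. No stereocentre is created. The step needs mode selectivity, Claisen (C4a onto C8a) over aldol (C8 onto the C4 ketone, leading to a resorcylate), over O-lactonisation to a pyrone and over any reaction from the benzylic C3: magnesium binds the C4/C5 1,3-diketone more firmly than the β-keto ester end, so C4 sits as an enolate oxygen and is a poor aldol acceptor, further shielded by the ortho-methoxylated benzyl group, while the ester stays the best electrophile; a pyrone formed on the side is reopened by methoxide, and C3, activated by one carbonyl only, is not deprotonated by methoxide. Because 23 has two equivalent ortho hydroxyls the fold leaves no regiochemical question for ring C, and because the medium is basic the prenyl and allyl groups pass through unchanged.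

Step 11
Reactants: 23 2-[4-(allyloxy)-2-methoxy-5-(3-methylbut-2-enyl)phenyl]-1-(2,4,6-trihydroxyphenyl)ethanone
Product: 25 3-[4-(allyloxy)-2-methoxy-5-(3-methylbut-2-enyl)phenyl]-5,7-dihydroxy-4H-chromen-4-one, via enaminone 24 (not isolated)
Conditions: Me2NCH(OMe)2, toluene, 80 °C; aq. NH4Cl work-up
Reagents that add atoms: N,N-dimethylformamide dimethyl acetal, COC(OC)N(C)C
Why: Deoxybenzoin route to isoflavones; condensation at the activated C3 methylene gives enaminone 24, either of the two equivalent ortho phenols adds to C2 and dimethylamine is lost, all without acid, and any stray methylation by the acetal would fall on the most acidic para hydroxyl, the one methylated in step 12 anyway.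

Step 12
Reactants: 25 3-[4-(allyloxy)-2-methoxy-5-(3-methylbut-2-enyl)phenyl]-5,7-dihydroxy-4H-chromen-4-one
Product: 26 3-[4-(allyloxy)-2-methoxy-5-(3-methylbut-2-enyl)phenyl]-5-hydroxy-7-methoxy-4H-chromen-4-one
Conditions: MeI (1.05 equiv), K2CO3, acetone, rt → 40 °C
Reagents that add atoms: iodomethane, CI
Why: Selective Williamson methylation; the 7-OH is a free vinylogous acid while the 5-OH is locked in a hydrogen bond to the C4 carbonyl, so one equivalent of MeI with a weak base should alkylate O7 only.

Step 13
Reactants: 26 3-[4-(allyloxy)-2-methoxy-5-(3-methylbut-2-enyl)phenyl]-5-hydroxy-7-methoxy-4H-chromen-4-one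
Product: 28 (3R,4R)-3-[4-(allyloxy)-2-methoxy-5-(3-methylbut-2-enyl)phenyl]-7-methoxychroman-4,5-diol (cis), via racemising isoflavanone 27 (not isolated)
Conditions: RuCl[(R,R)-TsDPEN](p-cymene) (5 mol %), HCO2H/Et3N (1:1), EtOAc, 40 °C
Reagents that add atoms: none
Why: Noyori-type asymmetric transfer hydrogenation cascade known for isoflavones; the ruthenium hydride first reduces C2=C3 by conjugate addition to give 27, whose C3–H is epimerised quickly by Et3N, and the (R,R)-catalyst then delivers hydride to the Si face of C4 (ring A held under the η6-arene by C–H/π attraction) of only that enantiomer whose 3-aryl group points away from the incoming hydride, which sets 4R and, by dynamic kinetic resolution, 3R in the cis relationship, while the outer-sphere catalyst leaves isolated alkenes alone and the amine-rich medium spares the acid-labile benzylic alcohol.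

Step 14
Reactants: 28 (3R,4R)-3-[4-(allyloxy)-2-methoxy-5-(3-methylbut-2-enyl)phenyl]-7-methoxychroman-4,5-diol
Product: 29 (3R,4R)-3-[4-hydroxy-2-methoxy-5-(3-methylbut-2-enyl)phenyl]-7-methoxychroman-4,5-diol (cis; target)
Conditions: Pd(PPh3)4 (5 mol %), morpholine, THF (degassed), rt
Reagents that add atoms: none
Why: Tsuji–Trost-type deallylation; zerovalent palladium ionises the aryl allyl ether to a π-allyl complex that morpholine intercepts, and the neutral to basic medium leaves the C4 benzylic alcohol, both stereocentres and the prenyl group untouched.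

## Compound list

1 | 4-hydroxy-2-methoxybenzaldehyde | COc1cc(O)ccc1C=O | starting material
2 | 5-bromo-4-hydroxy-2-methoxybenzaldehyde | COc1cc(O)c(Br)cc1C=O | intermediate
3 | allyl bromide | C=CCBr | starting material
4 | 4-(allyloxy)-5-bromo-2-methoxybenzaldehyde | C=CCOc1cc(OC)c(C=O)cc1Br | intermediate
5 | 2-[4-(allyloxy)-5-bromo-2-methoxyphenyl]-1,3-dioxolane | C=CCOc1cc(OC)c(C2OCCO2)cc1Br | intermediate
6 | prenyl bromide (1-bromo-3-methylbut-2-ene) | CC(C)=CCBr | starting material
7 | [2-(allyloxy)-5-(1,3-dioxolan-2-yl)-4-methoxyphenyl]lithium | [Li]c1cc(C2OCCO2)c(OC)cc1OCC=C | intermediate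
8 | 2-[4-(allyloxy)-2-methoxy-5-(3-methylbut-2-enyl)phenyl]-1,3-dioxolane | C=CCOc1cc(OC)c(C2OCCO2)cc1CC=C(C)C | intermediate
9 | 4-(allyloxy)-2-methoxy-5-(3-methylbut-2-enyl)benzaldehyde | C=CCOc1cc(OC)c(C=O)cc1CC=C(C)C | intermediate
10 | N-{2-[4-(allyloxy)-2-methoxy-5-(3-methylbut-2-enyl)phenyl]-1-tosylvinyl}formamide | O=CNC(=Cc1cc(CC=C(C)C)c(OCC=C)cc1OC)S(=O)(=O)c1ccc(C)cc1 | intermediate
11 | 2-[4-(allyloxy)-2-methoxy-5-(3-methylbut-2-enyl)phenyl]acetonitrile | N#CCc1cc(CC=C(C)C)c(OCC=C)cc1OC | intermediate
12 | 2-[4-(allyloxy)-2-methoxy-5-(3-methylbut-2-enyl)phenyl]acetamide | NC(=O)Cc1cc(CC=C(C)C)c(OCC=C)cc1OC | intermediate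
13 | 2-[4-(allyloxy)-2-methoxy-5-(3-methylbut-2-enyl)phenyl]acetic acid | OC(=O)Cc1cc(CC=C(C)C)c(OCC=C)cc1OC | intermediate
14 | 2,2,6-trimethyl-4H-1,3-dioxin-4-one | CC1=CC(=O)OC(C)(C)O1 | starting material
15 | lithium 2,2-dimethyl-6-methylene-6H-1,3-dioxin-4-olate | [Li+].C=C1C=C([O-])OC(C)(C)O1 | intermediate
16 | 2,2-dimethyl-6-(2-oxopropyl)-4H-1,3-dioxin-4-one | CC(=O)CC1=CC(=O)OC(C)(C)O1 | intermediate
17 | 2-[4-(allyloxy)-2-methoxy-5-(3-methylbut-2-enyl)phenyl]-1-(1H-imidazol-1-yl)ethanone | O=C(Cc1cc(CC=C(C)C)c(OCC=C)cc1OC)n1ccnc1 | intermediate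
18 | dilithium dienolate (dianion) of 16 | [Li+].[Li+].C=C([O-])C=C1C=C([O-])OC(C)(C)O1 | intermediate
19 | 6-{5-[4-(allyloxy)-2-methoxy-5-(3-methylbut-2-enyl)phenyl]-2,4-dioxopentyl}-2,2-dimethyl-4H-1,3-dioxin-4-one | CC1(C)OC(=O)C=C(CC(=O)CC(=O)Cc2cc(CC=C(C)C)c(OCC=C)cc2OC)O1 | intermediate
20 | 8-[4-(allyloxy)-2-methoxy-5-(3-methylbut-2-enyl)phenyl]oct-1-ene-1,3,5,7-tetraone (acylketene) | O=C=CC(=O)CC(=O)CC(=O)Cc1cc(CC=C(C)C)c(OCC=C)cc1OC | intermediate
21 | methyl 8-[4-(allyloxy)-2-methoxy-5-(3-methylbut-2-enyl)phenyl]-3,5,7-trioxooctanoate | COC(=O)CC(=O)CC(=O)CC(=O)Cc1cc(CC=C(C)C)c(OCC=C)cc1OC | intermediate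
22 | 2-{[4-(allyloxy)-2-methoxy-5-(3-methylbut-2-enyl)phenyl]acetyl}cyclohexane-1,3,5-trione | O=C1CC(=O)C(C(=O)Cc2cc(CC=C(C)C)c(OCC=C)cc2OC)C(=O)C1 | intermediate
23 | 2-[4-(allyloxy)-2-methoxy-5-(3-methylbut-2-enyl)phenyl]-1-(2,4,6-trihydroxyphenyl)ethanone | O=C(Cc1cc(CC=C(C)C)c(OCC=C)cc1OC)c1c(O)cc(O)cc1O | intermediate
24 | 2-[4-(allyloxy)-2-methoxy-5-(3-methylbut-2-enyl)phenyl]-3-(dimethylamino)-1-(2,4,6-trihydroxyphenyl)prop-2-en-1-one | CN(C)C=C(C(=O)c1c(O)cc(O)cc1O)c1cc(CC=C(C)C)c(OCC=C)cc1OC | intermediate
25 | 3-[4-(allyloxy)-2-methoxy-5-(3-methylbut-2-enyl)phenyl]-5,7-dihydroxy-4H-chromen-4-one | O=c1c(-c2cc(CC=C(C)C)c(OCC=C)cc2OC)coc2cc(O)cc(O)c12 | intermediate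
26 | 3-[4-(allyloxy)-2-methoxy-5-(3-methylbut-2-enyl)phenyl]-5-hydroxy-7-methoxy-4H-chromen-4-one | COc1cc(O)c2c(c1)occ(-c1cc(CC=C(C)C)c(OCC=C)cc1OC)c2=O | intermediate
27 | 3-[4-(allyloxy)-2-methoxy-5-(3-methylbut-2-enyl)phenyl]-5-hydroxy-7-methoxychroman-4-one (racemic, epimerising at C3) | COc1cc(O)c2c(c1)OCC(c1cc(CC=C(C)C)c(OCC=C)cc1OC)C2=O | intermediate
28 | (3R,4R)-3-[4-(allyloxy)-2-methoxy-5-(3-methylbut-2-enyl)phenyl]-7-methoxychroman-4,5-diol (cis) | COc1cc(O)c2c(c1)OC[C@@H](c1cc(CC=C(C)C)c(OCC=C)cc1OC)[C@H]2O | intermediate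
29 | (3R,4R)-3-[4-hydroxy-2-methoxy-5-(3-methylbut-2-enyl)phenyl]-7-methoxychroman-4,5-diol (cis; CNP0265409.1) | COc1cc(O)c2c(c1)OC[C@@H](c1cc(CC=C(C)C)c(O)cc1OC)[C@H]2O | target

## Step count and risks

Total step count: 14.
Longest linear sequence: 13 (steps 1–6 and 8–14). Step 7 is a one-step side branch.

**Risk 1, step 10.**
- What may go wrong: the polyenolate may close through the aldol mode or by O-lactonisation, or methoxide may cut the chain by retro-Claisen cleavage, so that the Claisen fold is only a minor pathway.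
- Fallback (ring A bought instead of folded): it sets out from acid 13. CDI and MeNHOMe·HCl convert 13 into the Weinreb amide F1.
- Phloroglucinol is protected with MOMCl/i-Pr2NEt as 1,3,5-tris(methoxymethoxy)benzene F2.
- Directed ortho-metalation of F2 (n-BuLi, THF, 0 °C) gives the 2-lithio derivative F3, which is added to F1 at −78 °C to give the tris-MOM deoxybenzoin F4.
- Short treatment with dilute HCl in MeOH at room temperature removes the three acetals. The prenyl group is safe because the phenol next to it is still allylated. The route is rejoined at 23.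

**Risk 2, step 8.**
- What may go wrong: proton transfer from the acidic benzylic position of the acyl donor to the dianion, or O-acylation, may outrun C-acylation.
- Fallback (aldol addition and oxidation instead of acylation): it sets out from nitrile 11. Reduction with i-Bu2AlH (toluene, −78 °C) and buffered hydrolysis give the arylacetaldehyde F5.
- Dianion 18, made as in step 8 without zinc, is added to F5 at −78 °C to give the β-hydroxy ketone F6, which is racemic; its stereocentre is erased in the next operation.
- Dess–Martin periodinane with NaHCO3 in CH2Cl2 oxidises F6 to the 1,3-diketone. The route is rejoined at 19.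

**Risk 3, step 13.**
- What may go wrong: the conjugate reduction may stall, the hydrogen-bonded C4 carbonyl may be reduced too slowly for racemisation to keep the resolution dynamic, facial and cis selectivity may erode, or the product alcohol may ionise.
- Fallback (chelation removed and the two reductions separated): it sets out from 26. Allylation with allyl bromide 3 and K2CO3 in DMF at 60 °C gives the 5-O-allyl isoflavone F7.
- LiBH(s-Bu)3 in THF at −78 °C performs the 1,4-reduction to the racemic isoflavanone F8.
- The same ruthenium catalyst then only has to carry out the ketone reduction with dynamic kinetic resolution, giving the cis-(3R,4R) alcohol F9.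
- Pd(PPh3)4/morpholine removes both allyl groups at once. The route is rejoined at 29.

## Further compounds

F1 | step 10 | 2-[4-(allyloxy)-2-methoxy-5-(3-methylbut-2-enyl)phenyl]-N-methoxy-N-methylacetamide | CON(C)C(=O)Cc1cc(CC=C(C)C)c(OCC=C)cc1OC
F2 | step 10 | 1,3,5-tris(methoxymethoxy)benzene | COCOc1cc(OCOC)cc(OCOC)c1
F3 | step 10 | [2,4,6-tris(methoxymethoxy)phenyl]lithium | [Li]c1c(OCOC)cc(OCOC)cc1OCOC
F4 | step 10 | 2-[4-(allyloxy)-2-methoxy-5-(3-methylbut-2-enyl)phenyl]-1-[2,4,6-tris(methoxymethoxy)phenyl]ethanone | COCOc1cc(OCOC)c(C(=O)Cc2cc(CC=C(C)C)c(OCC=C)cc2OC)c(OCOC)c1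
F5 | step 8 | 2-[4-(allyloxy)-2-methoxy-5-(3-methylbut-2-enyl)phenyl]acetaldehyde | O=CCc1cc(CC=C(C)C)c(OCC=C)cc1OC
F6 | step 8 | 6-{5-[4-(allyloxy)-2-methoxy-5-(3-methylbut-2-enyl)phenyl]-4-hydroxy-2-oxopentyl}-2,2-dimethyl-4H-1,3-dioxin-4-one (racemic) | CC1(C)OC(=O)C=C(CC(=O)CC(O)Cc2cc(CC=C(C)C)c(OCC=C)cc2OC)O1
F7 | step 13 | 5-(allyloxy)-3-[4-(allyloxy)-2-methoxy-5-(3-methylbut-2-enyl)phenyl]-7-methoxy-4H-chromen-4-one | COc1cc(OCC=C)c2c(c1)occ(-c1cc(CC=C(C)C)c(OCC=C)cc1OC)c2=O
F8 | step 13 | 5-(allyloxy)-3-[4-(allyloxy)-2-methoxy-5-(3-methylbut-2-enyl)phenyl]-7-methoxychroman-4-one (racemic) | COc1cc(OCC=C)c2c(c1)OCC(c1cc(CC=C(C)C)c(OCC=C)cc1OC)C2=O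
F9 | step 13 | (3R,4R)-5-(allyloxy)-3-[4-(allyloxy)-2-methoxy-5-(3-methylbut-2-enyl)phenyl]-7-methoxychroman-4-ol (cis) | COc1cc(OCC=C)c2c(c1)OC[C@@H](c1cc(CC=C(C)C)c(OCC=C)cc1OC)[C@H]2O
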